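Readings and results come from a simulation with made-up constants; the scatter is artificial.

Two numbers and a trend are asked, all about how far L gets on the X charged.

common to all: L 0.12 M
- alder: X 0.16 M; run made earlier
- elm: X 0.17 M; run made earlier
- Tuesday's: X 0.200 M; time 8.0 h
- Sunday's: X 0.130 M; time 8.0 h

| run | time / h | L / % | J / % |
|---|---|---|---|
| alder | 0.667 | 63.2 | 29.4 |
| alder | 2.00 | 37.9 | 48.9 |
| alder | 4.00 | 25.4 | 58.1 |
| alder | 6.00 | 20.2 | 62.7 |
| alder | 8.00 | 17.6 | 64.3 |
| elm | 1.50 | 42.1 | 46.3 |
| elm | 3.00 | 28.9 | 57.5 |
| elm | 5.00 | 21.2 | 63.7 |
| elm | 6.00 | 18.6 | 65.4 |
| elm | 8.00 | 15.5 | 66.7 |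

(readings scatter by 0.5 percentage points)

- percentages count the L that a species holds: one Q counts as two
- steps thought possible: L + X -> Z + J; X + Z <-> D; Z -> G; 2 L -> Q

1. part of the L that has reacted at the end, Tuesday's
2. part of the L that has reacted at the end, Sunday's
3. what raising the concentration of X from its lowest to its highest value here does to the part of the L that has reacted (changes below 5 percentage points count as none) (no change / it falls / it rises)

If each Z formed ties up a second X as D, each J costs two X, and X is the limiting reagent at that price. J should then stall near the X allowance: half the X charged, as a percentage of the L charged. For alder that is 66.7% against a last reading of 64.3%, and for elm 70.8% against 66.7%, both readings lying just below. For Sunday's flask the allowance is 54.2%.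

L gone but not held as J stood at 18 percentage points at the end of alder, so Sunday's reacted share comes to 72.3%. That gap is the weak link, since it was taken as fixed. If it is Q, it grows with the square of L, and at the end Sunday's L, reckoned near 27.7% against alder's last reading of 17.6%, loses L that way 2.48 times as fast. Alder's gap grew 1.6 points from 4.00 h to 8.00 h, so that growth is added at this multiple, and my number is 76.2%.

In Tuesday's flask, allowance plus gap is 101%, above the whole charge, so the allowance gives no stop. Carrying the alder-to-elm gain forward, which rests on readings with a scatter of 0.5 points, gives 90.8%.

The forecast, reasoning that “each Z formed ties up a second X as D”, says 88.5% for Tuesday's and 76% for Sunday's, and for X raised from its lowest to its highest value, it rises; my Sunday's number lies close to that.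

The flasks give 89.9% for Tuesday's and 77.9% for Sunday's, and for X raised from its lowest to its highest value, it rises, by 12 points.

    L + X → Z + J (k = 4.71 /M/h)
    X + Z ⇌ D, settled at all times (K = 2000 /M)
    Z → G (k = 0.108 /h)
    2 L → Q (k = 0.720 /M/h)

In Sunday's flask L goes to J 2.8 times as fast as to Q at 0.766 h, but 0.84 times as fast at 8.00 h. By then J stands at 53.8% against the allowance of 54.2%, and free X at 5.24% of its charge.

For a neighbour, Sunday's flask with 0.048 M of L, the allowance is 135%, above the whole charge, so X should not stop J. It gives J 86.1%, with 37% of the X left and 93.0% of the L reacted.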